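## Analysis of the target

The target is an achiral diarylmethane. A 3-methylisocoumarin (1H-isochromen-1-one: benzo ring A, C4a to C8a, fused to the enol lactone ring C1–O2–C3–C4) is joined through one methylene carbon at C5 to a benzene ring B (C1′ at the bridge, C2′ OMe, C4′ OH, C6′ CH2OMe). There is no stereocentre and no alkene geometry to set, so the whole difficulty is positional. In ring A the bridge must sit at C5, next to the free hydroxyl on C6, and not at C7 between the two oxygens, and O6 must stay free while O8 is a methyl ether. In ring B the bridge carbon stands between a methoxy and a methoxymethyl group, para to a free phenol, and C6′ is meta to both oxygens, where electrophilic substitution does not go. Sensitive functions are the enol lactone (opened by hydroxide, alkoxides and hydrides), the two electron-rich phenolic rings (oxidation, capture of any electrophile released in a deprotection) and the doubly activated diarylmethane, which hot strong acid could cleave. The strategy rests on the oxygen pattern of ring A: read from the lactone carbonyl, C1–C8a–C8(OMe)–C7–C6 with O6 are, in this order, C2–C3–C4(OMe)–C5–C6 and the ring oxygen of 4-methoxy-6-methyl-2H-pyran-2-one 9, and C5 is its methyl carbon. Ring A can therefore be grown from 9 by acylation and benzylation at that carbon, then pyranone opening and aldol closure of C8a onto C4a.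

## Retrosynthetic reasoning

**19 to 17 (through 18).** The C1–O2 bond of the enol lactone is cut first. The lactone is the function least tolerant of base and nucleophiles, so it should be made last and under acid. Opening gives keto ester 18, whose ketone is carried as the dioxolane in 17. The forward reaction has to hydrolyse the ketal and let the enol oxygen acylate on the neighbouring methyl ester, in one operation.

**17 to 16.** The O4′–Si bond is cut. Ring B carries its phenol as a silyl ether from the beginning (see the last paragraph). It is removed with buffered fluoride before the acid step, so fluoride never meets the lactone and no electrophile is released beside two nucleophilic rings.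

**16 to 13 (key disconnection).** The C4a–C8a bond of ring A is cut. Retro-aldol and retro-dehydration unfold the benzoate to the open chain 14, which is the methanolysis product of pyranone 13. This is the one cut that turns the pentasubstituted ring A into a chain in which O8 is already an enol methyl ether, O6 is a ketone (later a free phenol) and the bridge already sits on C5. The forward reaction must open the lactone of 13, close C8a onto the C4a ketone, lose water and aromatize, through 14 and 15.

**13 to 12 and 8.** The bond between C5 and the bridging CH2 is cut. In 12, C5 is a methylene flanked by the pyranone and a ketone, the most acidic carbon of the molecule, so a weak base suffices and the route is convergent. The reverse order (benzylation of the methyl group of 9 first, acylation second) was not taken. It would need two cryogenic lithiations with ring B on board and the acylation of a secondary carbanion by an enolizable ester.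

**12 to 9 and 10.** The C5–C4a bond is cut. The lithiated methyl group of 9 (compound 11) is acylated by ester 10, which delivers C4a, C4, C3 and the C3 methyl group with C3 already masked.

**8 to 7 to 6.** The benzylic bromide comes from the alcohol and the alcohol from the aldehyde. The bromide is made last and used at once, because an electron-rich benzylic halide with a neighbouring ether oxygen does not store well.

**6 to 2 to 1.** The C6′–CH2OMe bond is cut. C6′ is out of reach of electrophiles but is the only free position ortho to the formyl group, so it is metalated through the amino alkoxide 3 (giving 4, then 5). Starting from 1, the 2-OMe/4-OH pattern of ring B is bought with the formyl carbon (the later bridge) in place, so no choice between the two oxygens has to be made. The phenol is protected as the bulky silyl ether 2 for three reasons: it shields C3′ and C5′ and does not direct metalation, it makes the benzylic bromide less prone to ionize than an alkoxy group would, and its removal sets free no formaldehyde equivalent.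

## Alternatives that were turned down

**Alternative 1:** Ring B is the ring that is made, not ring A. The cut goes through C1′–C2′ and C5′–C6′ and leads to ynone A2 (8-methoxy-6-(methoxymethoxy)-5-(4-methoxybut-2-ynoyl)-3-methyl-1H-isochromen-1-one), whose carbonyl carbon is the later bridge, and diene A3 (1,1-dimethoxy-3-(trimethylsilyloxy)buta-1,3-diene). On heating, the CH2 terminus of A3 should add to the β-carbon of A2 (the later C6′) and the ketene acetal carbon to the α-carbon (C1′). Loss of methanol and of the silyl group would give benzophenone A1 (5-[4-hydroxy-2-methoxy-6-(methoxymethyl)benzoyl]-8-methoxy-6-(methoxymethoxy)-3-methyl-1H-isochromen-1-one).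
- For: the ring B pattern follows from the polarity of the two partners, with both oxygens differentiated and no directed metalation. On this point it is stronger than the chosen route, which spends four steps and an ortho-lithiation on ring B.
- Against: the bridge arrives one oxidation level too high. The ketone of A1, flanked by four ortho substituents, must be reduced to CH2 beside an enol lactone that hydrides open and an acetal that the acid of an ionic hydrogenation removes.
- Against: A2 presupposes a finished isocoumarin acylated at C5 and not at C7, which leaves the positional problem of ring A unsolved. Ring A and the lactone also need their own sequence, so no steps are saved.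
- In exchange the chosen strategy offers a bridge that is CH2 from the start and a C5 substituent that is in place before ring A exists.

**Alternative 2:** C4–C4a and C1–C8a are cut together, so that both carbon substituents of ring A come from one malonate. Aryl bromide A5 ([3-bromo-5-methoxy-2-{[2-methoxy-6-(methoxymethyl)-4-(triisopropylsilyloxy)phenyl]methyl}phenoxy]triisopropylsilane) would be deprotonated between bromine and methoxy by the hindered amide A7 (lithium 2,2,6,6-tetramethylpiperidide) to give the C4a–C8a aryne. The lithium enolate of A6 (dimethyl malonate) adds at C4a, the aryl anion at C8a attacks an ester group, and opening of the four-membered alkoxide gives homophthalate A4 (methyl 6-methoxy-2-(2-methoxy-2-oxoethyl)-3-{[2-methoxy-6-(methoxymethyl)-4-(triisopropylsilyloxy)phenyl]methyl}-4-(triisopropylsilyloxy)benzoate).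
- For: one step installs C1 and C4, with the direction of addition fixed by the C8 methoxy group. As a single carbon–carbon bond-forming event it is as efficient as the key step of the chosen route.
- Against: no ring of the target is closed, and C3 with its methyl group is still missing, so A4 needs acetylation, decarboxylation and lactonization.
- Against: A5 already contains the diarylmethane with the benzyl group between bromine and the silyloxy group, so the C5 placement problem is only moved into the synthesis of A5.
- Against: A7 can also deprotonate the doubly benzylic bridge, the nucleophile must add next to the bulky C5 substituent, and malonate enolates are modest aryne traps under amide-base conditions.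
- The chosen strategy forms ring A itself, with every substituent placed by enolate chemistry.

**Alternative 3:** The C6–C7 bond is cut by a retro-electrocyclization, with the lactone ring present from the start. Acid A9 (2-[3-(1-methoxyethenyl)-6-methyl-2-oxo-2H-pyran-4-yl]-3-[2-methoxy-6-(methoxymethyl)-4-(methoxymethoxy)phenyl]propanoic acid) would be activated as a mixed anhydride with a hindered acyl chloride and a tertiary amine. Elimination gives a ketene at C6, and the triene C7=C8–C8a=C4a–C5=C6 closes thermally and tautomerizes to phenol A8 (6-hydroxy-8-methoxy-5-{[2-methoxy-6-(methoxymethyl)-4-(methoxymethoxy)phenyl]methyl}-3-methyl-1H-isochromen-1-one).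
- For: the key step ends at the complete isocoumarin with O6 free and O8 methylated, and only one deprotection follows. After the key step it is shorter than the chosen route (one step against two).
- Against: A9 is the hard part. It is a 3,4-disubstituted 6-methylpyranone carrying an acid-labile enol ether next to a free carboxylic acid, with a branched side chain on C4 that must be attached to a 3-acyl-4-hydroxypyranone template by an uncertain carbon–carbon coupling.
- Against: the ketene can dimerize or be trapped by the amine, and the final acetal cleavage releases a formaldehyde equivalent beside two electron-rich rings.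
- The chosen strategy reaches its precursor 13 from a commercial pyranone by two enolate reactions, and its last deprotections release no electrophile.

Key step: step 7

## Remarks before the steps

- Numbering: isocoumarin positions C1 to C8a and primed positions for ring B are used for all intermediates, according to where each atom ends up.
- Stereochemistry: compounds 3, 4, 5, 13 and 14 are racemic and 15 is a mixture of diastereomers. All these stereocentres are lost again, so their SMILES carry no configuration.
- Assumption: the aryl silyl ether is taken to survive Mg(OMe)2 in methanol. Any part that is cleaved in step 7 is compound 17, the product of step 8, so the route converges either way.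

## Route

Step 1
Reactants: 1 4-hydroxy-2-methoxybenzaldehyde
Product: 2 2-methoxy-4-(triisopropylsilyloxy)benzaldehyde
Conditions: iPr3SiCl, imidazole, DMF, rt
Reagents that add atoms: chlorotriisopropylsilane, CC(C)[Si](Cl)(C(C)C)C(C)C
Why: Standard silylation of a phenol with a silyl chloride and imidazole. The bulky silyl ether is chosen because it neither directs nor permits ortho-lithiation at C3′ and C5′ and is later removed by fluoride without releasing an electrophile.

Step 2
Reactants: 2 2-methoxy-4-(triisopropylsilyloxy)benzaldehyde
Product: 6 2-methoxy-6-(methoxymethyl)-4-(triisopropylsilyloxy)benzaldehyde, via lithium amino alkoxide 3 (not isolated), via ring-lithiated amino alkoxide 4 (not isolated), via methoxymethylated amino alkoxide 5 (not isolated)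
Conditions: LiN(Me)CH2CH2NMe2 (from MeNHCH2CH2NMe2 and n-BuLi), THF, −20 °C; n-BuLi (3 equiv), −20 °C, 20 h; MeOCH2Cl (excess), −78 °C → rt; aq NH4Cl
Reagents that add atoms: chloromethyl methyl ether, COCCl
Why: Directed ortho-metalation through an α-amino alkoxide formed in the flask: the lithium amide masks the aldehyde as 3 and its chelating diamine arm delivers n-BuLi to C6′, the only free position ortho to the masked formyl group, while C3′ and C5′ are shielded by the silyl ether. The aryllithium 4 is alkylated by the chloromethyl ether to 5, and aqueous work-up returns the aldehyde.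

Step 3
Reactants: 6 2-methoxy-6-(methoxymethyl)-4-(triisopropylsilyloxy)benzaldehyde
Product: 7 [2-methoxy-6-(methoxymethyl)-4-(triisopropylsilyloxy)phenyl]methanol
Conditions: NaBH4, MeOH–THF, 0 °C
Reagents that add atoms: none
Why: Borohydride reduction of an aromatic aldehyde; the aryl silyl ether and the benzylic methyl ether are inert under these conditions.

Step 4
Reactants: 7 [2-methoxy-6-(methoxymethyl)-4-(triisopropylsilyloxy)phenyl]methanol
Product: 8 [4-(bromomethyl)-3-methoxy-5-(methoxymethyl)phenoxy]triisopropylsilane
Conditions: CBr4, PPh3, CH2Cl2, 0 °C; used crude at once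
Reagents that add atoms: tetrabromomethane, BrC(Br)(Br)Br
Why: Appel bromination of a primary benzylic alcohol under neutral conditions, which spares the silyl ether. The bromide is not stored or chromatographed because the ortho-methoxy group favours ionization.

Step 5
Reactants: 9 4-methoxy-6-methyl-2H-pyran-2-one; 10 ethyl (2-methyl-1,3-dioxolan-2-yl)acetate
Product: 12 4-methoxy-6-[3-(2-methyl-1,3-dioxolan-2-yl)-2-oxopropyl]-2H-pyran-2-one, via lithiated pyranone 11 (not isolated)
Conditions: LiN(iPr)2 (2.1 equiv), 9 (2.1 equiv), THF, −78 °C; then 10 (1 equiv), −78 → −30 °C; aq NH4Cl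
Reagents that add atoms: none
Why: Lateral lithiation of the 6-methyl group of the pyranone followed by Claisen-type acylation with the ester. The second equivalent of 11 deprotonates the more acidic product, which stops the reaction at monoacylation, and the dioxolane is inert to base at low temperature.

Step 6
Reactants: 12 4-methoxy-6-[3-(2-methyl-1,3-dioxolan-2-yl)-2-oxopropyl]-2H-pyran-2-one; 8 [4-(bromomethyl)-3-methoxy-5-(methoxymethyl)phenoxy]triisopropylsilane
Product: 13 rac-4-methoxy-6-{1-[2-methoxy-6-(methoxymethyl)-4-(triisopropylsilyloxy)phenyl]-4-(2-methyl-1,3-dioxolan-2-yl)-3-oxobutan-2-yl}-2H-pyran-2-one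
Conditions: K2CO3, acetone, 0 °C → rt
Reagents that add atoms: none
Why: Alkylation of a doubly activated methylene (between the pyranone and the ketone) with a benzylic bromide under weak base, as for a 1,3-dicarbonyl compound; the delocalized carbon nucleophile and the benzylic halide favour C- over O-alkylation, and the hindered product resists a second alkylation. The new stereocentre at C5 is formed racemic and is destroyed in step 7.

Step 7
Reactants: 13 rac-4-methoxy-6-{1-[2-methoxy-6-(methoxymethyl)-4-(triisopropylsilyloxy)phenyl]-4-(2-methyl-1,3-dioxolan-2-yl)-3-oxobutan-2-yl}-2H-pyran-2-one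
Product: 16 methyl 4-hydroxy-2-methoxy-5-{[2-methoxy-6-(methoxymethyl)-4-(triisopropylsilyloxy)phenyl]methyl}-6-[(2-methyl-1,3-dioxolan-2-yl)methyl]benzoate, via open-chain enoate 14 (not isolated), via aldol adduct 15 (not isolated)
Conditions: Mg(OMe)2 (5 equiv), MeOH, rt → 60 °C; aq NH4Cl
Reagents that add atoms: magnesium dimethoxide, CO[Mg]OC; methanol, CO
Why: Methoxide from Mg(OMe)2 adds to the lactone carbonyl (pyranone C2, the later C1) and the ring opens to the E-enoate 14, in which magnesium binds the C6/C4a dicarbonyl unit around C5. Deprotonation at C7 gives the ester dienolate, which attacks the C4a ketone through its α-carbon C8a; this forms the C4a–C8a bond and closes ring A in a 6-(enolexo)-exo-trig aldol reaction to 15. Loss of water across C4a–C8a and enolization of the C6 ketone then give benzoate 16, and this aromatization is the irreversible step that drains the earlier equilibria. The closest known reaction is the base-induced opening of 6-(2-oxoalkyl)-4-methoxy-2-pyranones with aldol closure to 4-hydroxy-2-methoxybenzoates, a laboratory copy of the orsellinate-type polyketide fold; 13 differs only in the substituent on C5. No stereocentre is formed, and the one in 13 disappears. The aldol has to win over three other paths: attack of the C5 carbanion on the ester carbonyl C1 (a Claisen closure that here gives a quaternary triketone that cannot aromatize and can revert), attack of a C4 carbanion on C8 with loss of methoxide, and cleavage of the 1,3-diketone by methoxide. The dioxolane at C3 keeps C4 an ordinary ketone α-carbon and not a 1,3-diketone methylene, magnesium holds the diketone as its chelated enolate and brings C8a near C4a, and O8 arrives methylated and O6 free because they were the enol ether oxygen and the ring oxygen of the pyranone.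

Step 8
Reactants: 16 methyl 4-hydroxy-2-methoxy-5-{[2-methoxy-6-(methoxymethyl)-4-(triisopropylsilyloxy)phenyl]methyl}-6-[(2-methyl-1,3-dioxolan-2-yl)methyl]benzoate
Product: 17 methyl 4-hydroxy-5-{[4-hydroxy-2-methoxy-6-(methoxymethyl)phenyl]methyl}-2-methoxy-6-[(2-methyl-1,3-dioxolan-2-yl)methyl]benzoate
Conditions: Bu4NF, AcOH (1:1), THF, 0 °C
Reagents that add atoms: none
Why: Fluoride cleavage of an aryl silyl ether; acetic acid buffers the phenoxide, so the ester and the dioxolane are untouched. No electrophilic fragment is released next to the two electron-rich rings.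

Step 9
Reactants: 17 methyl 4-hydroxy-5-{[4-hydroxy-2-methoxy-6-(methoxymethyl)phenyl]methyl}-2-methoxy-6-[(2-methyl-1,3-dioxolan-2-yl)methyl]benzoate
Product: 19 6-hydroxy-5-{[4-hydroxy-2-methoxy-6-(methoxymethyl)phenyl]methyl}-8-methoxy-3-methyl-1H-isochromen-1-one, via keto ester 18 (not isolated)
Conditions: CF3CO2H–H2O (9:1), 0 °C → rt
Reagents that add atoms: water, O
Why: Acid hydrolysis of the dioxolane gives methyl ketone 18, whose enol oxygen attacks the neighbouring methyl ester in a six-membered acyl substitution with loss of methanol (enol lactonization of a 2-(2-oxopropyl)benzoate) to give the 3-methylisocoumarin. The unactivated benzylic methyl ether of ring B and the diarylmethane should tolerate this short exposure at room temperature.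

## Compound list

1 | 4-hydroxy-2-methoxybenzaldehyde | COc1cc(O)ccc1C=O | starting material
2 | 2-methoxy-4-(triisopropylsilyloxy)benzaldehyde | COc1cc(O[Si](C(C)C)(C(C)C)C(C)C)ccc1C=O | intermediate
3 | lithium {[2-(dimethylamino)ethyl](methyl)amino}[2-methoxy-4-(triisopropylsilyloxy)phenyl]methanolate (racemic) | [Li]OC(N(C)CCN(C)C)c1ccc(O[Si](C(C)C)(C(C)C)C(C)C)cc1OC | intermediate (not isolated)
4 | lithium {[2-(dimethylamino)ethyl](methyl)amino}[2-lithio-6-methoxy-4-(triisopropylsilyloxy)phenyl]methanolate (racemic) | [Li]OC(N(C)CCN(C)C)c1c([Li])cc(O[Si](C(C)C)(C(C)C)C(C)C)cc1OC | intermediate (not isolated)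
5 | lithium {[2-(dimethylamino)ethyl](methyl)amino}[2-methoxy-6-(methoxymethyl)-4-(triisopropylsilyloxy)phenyl]methanolate (racemic) | [Li]OC(N(C)CCN(C)C)c1c(COC)cc(O[Si](C(C)C)(C(C)C)C(C)C)cc1OC | intermediate (not isolated)
6 | 2-methoxy-6-(methoxymethyl)-4-(triisopropylsilyloxy)benzaldehyde | COCc1cc(O[Si](C(C)C)(C(C)C)C(C)C)cc(OC)c1C=O | intermediate
7 | [2-methoxy-6-(methoxymethyl)-4-(triisopropylsilyloxy)phenyl]methanol | COCc1cc(O[Si](C(C)C)(C(C)C)C(C)C)cc(OC)c1CO | intermediate
8 | [4-(bromomethyl)-3-methoxy-5-(methoxymethyl)phenoxy]triisopropylsilane | COCc1cc(O[Si](C(C)C)(C(C)C)C(C)C)cc(OC)c1CBr | intermediate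
9 | 4-methoxy-6-methyl-2H-pyran-2-one | COc1cc(=O)oc(C)c1 | starting material
10 | ethyl (2-methyl-1,3-dioxolan-2-yl)acetate | CCOC(=O)CC1(C)OCCO1 | starting material
11 | 6-(lithiomethyl)-4-methoxy-2H-pyran-2-one | COc1cc(=O)oc(C[Li])c1 | intermediate (not isolated)
12 | 4-methoxy-6-[3-(2-methyl-1,3-dioxolan-2-yl)-2-oxopropyl]-2H-pyran-2-one | COc1cc(=O)oc(CC(=O)CC2(C)OCCO2)c1 | intermediate
13 | rac-4-methoxy-6-{1-[2-methoxy-6-(methoxymethyl)-4-(triisopropylsilyloxy)phenyl]-4-(2-methyl-1,3-dioxolan-2-yl)-3-oxobutan-2-yl}-2H-pyran-2-one | COc1cc(=O)oc(c1)C(Cc1c(COC)cc(O[Si](C(C)C)(C(C)C)C(C)C)cc1OC)C(=O)CC1(C)OCCO1 | intermediate (precursor of the key step)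
14 | methyl (2E)-3-methoxy-6-{[2-methoxy-6-(methoxymethyl)-4-(triisopropylsilyloxy)phenyl]methyl}-8-(2-methyl-1,3-dioxolan-2-yl)-5,7-dioxooct-2-enoate (racemic) | COC(=O)/C=C(/OC)CC(=O)C(Cc1c(COC)cc(O[Si](C(C)C)(C(C)C)C(C)C)cc1OC)C(=O)CC1(C)OCCO1 | intermediate (not isolated)
15 | methyl 2-hydroxy-6-methoxy-3-{[2-methoxy-6-(methoxymethyl)-4-(triisopropylsilyloxy)phenyl]methyl}-2-[(2-methyl-1,3-dioxolan-2-yl)methyl]-4-oxocyclohex-5-ene-1-carboxylate (mixture of diastereomers) | COC(=O)C1C(OC)=CC(=O)C(Cc2c(COC)cc(O[Si](C(C)C)(C(C)C)C(C)C)cc2OC)C1(O)CC1(C)OCCO1 | intermediate (not isolated)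
16 | methyl 4-hydroxy-2-methoxy-5-{[2-methoxy-6-(methoxymethyl)-4-(triisopropylsilyloxy)phenyl]methyl}-6-[(2-methyl-1,3-dioxolan-2-yl)methyl]benzoate | COC(=O)c1c(OC)cc(O)c(Cc2c(COC)cc(O[Si](C(C)C)(C(C)C)C(C)C)cc2OC)c1CC1(C)OCCO1 | intermediate (product of the key step)
17 | methyl 4-hydroxy-5-{[4-hydroxy-2-methoxy-6-(methoxymethyl)phenyl]methyl}-2-methoxy-6-[(2-methyl-1,3-dioxolan-2-yl)methyl]benzoate | COC(=O)c1c(OC)cc(O)c(Cc2c(COC)cc(O)cc2OC)c1CC1(C)OCCO1 | intermediate
18 | methyl 4-hydroxy-5-{[4-hydroxy-2-methoxy-6-(methoxymethyl)phenyl]methyl}-2-methoxy-6-(2-oxopropyl)benzoate | COC(=O)c1c(OC)cc(O)c(Cc2c(COC)cc(O)cc2OC)c1CC(C)=O | intermediate (not isolated)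
19 | 6-hydroxy-5-{[4-hydroxy-2-methoxy-6-(methoxymethyl)phenyl]methyl}-8-methoxy-3-methyl-1H-isochromen-1-one | COCc1cc(O)cc(OC)c1Cc1c(O)cc(OC)c2c(=O)oc(C)cc12 | target

## Step count and least certain steps

Total: 9 steps. Longest linear sequence: 8 steps (1 → 2 → 6 → 7 → 8 → 13 → 16 → 17 → 19); the pyranone branch (9 and 10 → 12) joins at step 6.

**Step 7 (key step).** The C4a ketone is flanked by the branched C5 and a neopentyl-like CH2, so the aldol may be slow. The alternatives are then reclosure to the pyranone, methoxide cleavage of the 2-substituted 1,3-diketone, or β-elimination that opens the dioxolane from a C4 enolate. Methanolysis of the silyl ether may also occur but is harmless (see the assumption). The fallback brings in C3 only after ring A exists. It sets out from 9 and 8 and comes back to the route at 19.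
- Acylation of 11 with N-methoxy-N-methylacetamide gives 4-methoxy-6-(2-oxopropyl)-2H-pyran-2-one F1.
- Alkylation with 8 (K2CO3, acetone) gives the benzylated methyl ketone F2.
- Mg(OMe)2 in methanol, now acting on an unhindered methyl ketone without a β-oxygen, gives the toluate methyl 4-hydroxy-2-methoxy-5-{[2-methoxy-6-(methoxymethyl)-4-(triisopropylsilyloxy)phenyl]methyl}-6-methylbenzoate F3.
- Silylation (iPr3SiCl, imidazole) gives the bis-silyl ether F4.
- Lateral lithiation of the ring methyl group with LiN(iPr)2 at −78 °C and acetylation with N-methoxy-N-methylacetamide gives keto ester F5, which CF3CO2H closes to the bis-silylated isocoumarin F6.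
- Bu4NF with AcOH then gives 19.

**Step 2.** Metalation could occur at C3′ or C5′ in spite of the silyl group, butyllithium could attack silicon, or the excess butyllithium could consume the chloromethyl ether before the aryllithium is trapped. The fallback uses a carboxylate as directing group. It sets out from 2 and comes back at 7 (step 3 is then not needed). Oxidation with NaClO2 (NaH2PO4, 2-methylbut-2-ene, t-BuOH–H2O) gives 2-methoxy-4-(triisopropylsilyloxy)benzoic acid F7. s-BuLi with TMEDA in THF at −78 °C lithiates the lithium carboxylate at the free ortho position, and excess MeOCH2Cl alkylates both the aryllithium and the carboxylate to give methoxymethyl 2-methoxy-6-(methoxymethyl)-4-(triisopropylsilyloxy)benzoate F8. iBu2AlH reduces F8 to 7.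

**Step 5.** Proton transfer from the α-CH2 of ester 10 to 11 would give an ester enolate that can open the dioxolane by β-elimination, and 11 can also add to a second pyranone. The fallback replaces the ester by an aldehyde, which adds faster than it enolizes. It sets out from 10 and 9 and comes back at 12. iBu2AlH at −78 °C reduces 10 to (2-methyl-1,3-dioxolan-2-yl)acetaldehyde F9, 11 adds to F9 to give the secondary alcohol 6-[2-hydroxy-3-(2-methyl-1,3-dioxolan-2-yl)propyl]-4-methoxy-2H-pyran-2-one F10, and Dess–Martin periodinane oxidizes F10 to 12.

**Step 6.** Alkylation on the enolate oxygen rather than on carbon, a second alkylation, or ionization of 8 during the slow reaction of a hindered electrophile would lower the yield. The fallback forms the same bond by condensation and reduction. It sets out from 6 and 12 and comes back at 13 (steps 3 and 4 are then not needed). Knoevenagel condensation (piperidinium acetate, toluene, removal of water, or TiCl4 with pyridine) gives the arylidene ketone F11, and diethyl 2,6-dimethyl-1,4-dihydropyridine-3,5-dicarboxylate reduces its C=C bond to give 13.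

**Step 4.** The bromide may decompose as it forms: ionization assisted by the ortho-methoxy group, ring closure by the neighbouring methoxymethyl oxygen with loss of bromomethane, or self-alkylation of the electron-rich ring. The fallback avoids the halide. It sets out from 7 and 12 and comes back at 13: alkylation of the active methylene of 12 directly with alcohol 7 and (cyanomethylene)tributylphosphorane in toluene at 80 °C (Mitsunobu-type C-alkylation). It makes no new compound.

## Further compounds

F1 | step 7 | 4-methoxy-6-(2-oxopropyl)-2H-pyran-2-one | COc1cc(=O)oc(CC(C)=O)c1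
F2 | step 7 | rac-4-methoxy-6-{1-[2-methoxy-6-(methoxymethyl)-4-(triisopropylsilyloxy)phenyl]-3-oxobutan-2-yl}-2H-pyran-2-one | COc1cc(=O)oc(c1)C(Cc1c(COC)cc(O[Si](C(C)C)(C(C)C)C(C)C)cc1OC)C(C)=O
F3 | step 7 | methyl 4-hydroxy-2-methoxy-5-{[2-methoxy-6-(methoxymethyl)-4-(triisopropylsilyloxy)phenyl]methyl}-6-methylbenzoate | COC(=O)c1c(OC)cc(O)c(Cc2c(COC)cc(O[Si](C(C)C)(C(C)C)C(C)C)cc2OC)c1C
F4 | step 7 | methyl 2-methoxy-5-{[2-methoxy-6-(methoxymethyl)-4-(triisopropylsilyloxy)phenyl]methyl}-6-methyl-4-(triisopropylsilyloxy)benzoate | COC(=O)c1c(OC)cc(O[Si](C(C)C)(C(C)C)C(C)C)c(Cc2c(COC)cc(O[Si](C(C)C)(C(C)C)C(C)C)cc2OC)c1C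
F5 | step 7 | methyl 2-methoxy-5-{[2-methoxy-6-(methoxymethyl)-4-(triisopropylsilyloxy)phenyl]methyl}-6-(2-oxopropyl)-4-(triisopropylsilyloxy)benzoate | COC(=O)c1c(OC)cc(O[Si](C(C)C)(C(C)C)C(C)C)c(Cc2c(COC)cc(O[Si](C(C)C)(C(C)C)C(C)C)cc2OC)c1CC(C)=O
F6 | step 7 | 8-methoxy-5-{[2-methoxy-6-(methoxymethyl)-4-(triisopropylsilyloxy)phenyl]methyl}-3-methyl-6-(triisopropylsilyloxy)-1H-isochromen-1-one | COCc1cc(O[Si](C(C)C)(C(C)C)C(C)C)cc(OC)c1Cc1c(O[Si](C(C)C)(C(C)C)C(C)C)cc(OC)c2c(=O)oc(C)cc12
F7 | step 2 | 2-methoxy-4-(triisopropylsilyloxy)benzoic acid | COc1cc(O[Si](C(C)C)(C(C)C)C(C)C)ccc1C(=O)O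
F8 | step 2 | methoxymethyl 2-methoxy-6-(methoxymethyl)-4-(triisopropylsilyloxy)benzoate | COCOC(=O)c1c(COC)cc(O[Si](C(C)C)(C(C)C)C(C)C)cc1OC
F9 | step 5 | (2-methyl-1,3-dioxolan-2-yl)acetaldehyde | O=CCC1(C)OCCO1
F10 | step 5 | rac-6-[2-hydroxy-3-(2-methyl-1,3-dioxolan-2-yl)propyl]-4-methoxy-2H-pyran-2-one | COc1cc(=O)oc(CC(O)CC2(C)OCCO2)c1
F11 | step 6 | 4-methoxy-6-{1-[2-methoxy-6-(methoxymethyl)-4-(triisopropylsilyloxy)phenyl]-4-(2-methyl-1,3-dioxolan-2-yl)-3-oxobut-1-en-2-yl}-2H-pyran-2-one (alkene geometry not defined) | COc1cc(=O)oc(c1)C(=Cc1c(COC)cc(O[Si](C(C)C)(C(C)C)C(C)C)cc1OC)C(=O)CC1(C)OCCO1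
F0 | step 4 | none | none
A1 | alternative 1 | 5-[4-hydroxy-2-methoxy-6-(methoxymethyl)benzoyl]-8-methoxy-6-(methoxymethoxy)-3-methyl-1H-isochromen-1-one | COCc1cc(O)cc(OC)c1C(=O)c1c(OCOC)cc(OC)c2c(=O)oc(C)cc12
A2 | alternative 1 | 8-methoxy-6-(methoxymethoxy)-5-(4-methoxybut-2-ynoyl)-3-methyl-1H-isochromen-1-one | COCC#CC(=O)c1c(OCOC)cc(OC)c2c(=O)oc(C)cc12
A3 | alternative 1 | 1,1-dimethoxy-3-(trimethylsilyloxy)buta-1,3-diene | COC(OC)=CC(=C)O[Si](C)(C)C
A4 | alternative 2 | methyl 6-methoxy-2-(2-methoxy-2-oxoethyl)-3-{[2-methoxy-6-(methoxymethyl)-4-(triisopropylsilyloxy)phenyl]methyl}-4-(triisopropylsilyloxy)benzoate | COC(=O)Cc1c(Cc2c(COC)cc(O[Si](C(C)C)(C(C)C)C(C)C)cc2OC)c(O[Si](C(C)C)(C(C)C)C(C)C)cc(OC)c1C(=O)OC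
A5 | alternative 2 | [3-bromo-5-methoxy-2-{[2-methoxy-6-(methoxymethyl)-4-(triisopropylsilyloxy)phenyl]methyl}phenoxy]triisopropylsilane | COCc1cc(O[Si](C(C)C)(C(C)C)C(C)C)cc(OC)c1Cc1c(Br)cc(OC)cc1O[Si](C(C)C)(C(C)C)C(C)C
A6 | alternative 2 | dimethyl malonate | COC(=O)CC(=O)OC
A7 | alternative 2 | lithium 2,2,6,6-tetramethylpiperidide | [Li]N1C(C)(C)CCCC1(C)C
A8 | alternative 3 | 6-hydroxy-8-methoxy-5-{[2-methoxy-6-(methoxymethyl)-4-(methoxymethoxy)phenyl]methyl}-3-methyl-1H-isochromen-1-one | COCc1cc(OCOC)cc(OC)c1Cc1c(O)cc(OC)c2c(=O)oc(C)cc12
A9 | alternative 3 | rac-2-[3-(1-methoxyethenyl)-6-methyl-2-oxo-2H-pyran-4-yl]-3-[2-methoxy-6-(methoxymethyl)-4-(methoxymethoxy)phenyl]propanoic acid | COCc1cc(OCOC)cc(OC)c1CC(C(=O)O)c1cc(C)oc(=O)c1C(=C)OC
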